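The impurity is the one charge that differs between the alpha and eta runs, and dusk and summer carry more of it.

| flask | left-handed substrate | right-handed substrate | gas | free catalyst | impurity | remark | time |
|---|---|---|---|---|---|---|---|
| alpha | 19 mM | 19 mM | 8 mM (held) | 0.53 mol% | 15 µM | run made earlier |  |
| eta | 19 mM | 19 mM | 8 mM (held) | 0.53 mol% | 22 µM | run made earlier |  |
| summer | 19 mM | 19 mM | 8.0 mM (held) | 0.53 mol% | 30 µM |  | 2.0 d |
| dusk | 19 mM | 19 mM | 8.0 mM (held) | 0.53 mol% | 30 µM |  | 0.60 d |

- free catalyst is single-handed; left-handed substrate and right-handed substrate are mirror images of each other, charged as a racemate, each of them at the stated concentration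
- at the start none of partner is dissolved
- what was read earlier has a scatter of 1 percentage point, one standard deviation
- on the list of suspects stand: free catalyst + left-handed substrate <-> catalyst intermediate A; free catalyst + right-handed substrate <-> catalyst intermediate B; partner + catalyst intermediate A -> free catalyst + left-handed product; partner + catalyst intermediate B -> free catalyst + right-handed product; gas <-> partner; free catalyst + impurity -> spent catalyst; partner <-> dormant form
- an excess is the difference of the two amounts in percent of their sum
- an excess is below zero if the other one leads

* the winner by excess of right-handed substrate over left-handed substrate among what is left of the two; "neither" if no more than 2 percentage points parts them (summer / dusk / neither)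
* excess of right-handed substrate over left-handed substrate among what is left of the two at the end, summer
* excess of right-handed substrate over left-handed substrate among what is left of the two at the end, dusk

| run | time / d | right-handed substrate / % | left-handed substrate / % | left-handed product / % |
|---|---|---|---|---|
| alpha | 0.500 | 48.5 | 5.0 | 46.8 |
| alpha | 1.04 | 40.1 | 0.6 | 49.2 |
| alpha | 1.25 | 35.2 | 0 | 50.0 |
| alpha | 2.08 | 27.0 | 0.3 | 49.5 |
| alpha | 2.50 | 21.7 | 0 | 48.4 |
| eta | 0.208 | 47.5 | 26.8 | 24.7 |
| eta | 0.333 | 49.3 | 14.9 | 33.8 |
| eta | 0.625 | 44.5 | 0.9 | 47.8 |
| eta | 1.25 | 36.6 | 0 | 50.4 |
| eta | 2.50 | 24.1 | 0 | 50.6 |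

(each reading ± 1 percentage point)

We reckon with a frozen catalyst. Suppose the impurity acts as a catalyst poison early on, each impurity taking one catalyst. The share still working is then one minus the impurity over the catalyst charged, which for dusk and summer is the working share 70.2%. Alpha keeps 85.1% and eta 78.2%. With substrates, gas and catalyst charged alike, flasks should then stand alike at equal working time, the share multiplied by the clock.

The left-handed readings fit this. Eta at 0.333 d has a working time of 0.260 d and reads 14.9% left-handed substrate. Eta at 0.625 d has 0.489 d and reads 0.9%. Alpha at 0.500 d, with 0.425 d, falls between them in both time and reading, at 5.0%.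

That alpha row is also our dusk, whose working time is 0.421 d. Its 48.5% right-handed substrate against 5.0% left-handed gives us an excess of 81.3%, or 84.8% with one point of scatter on the left-handed reading. Summer's 1.40 d runs past alpha at 1.25 d, with 1.06 d and 0% left-handed substrate, so we put summer near 100%.

The forecast says summer, with 99.9% for summer and 90% for dusk, which is above our dusk figure. It shares our supposition: “I assume the impurity titrates catalyst roughly one-for-one”.

    free catalyst + left-handed substrate ⇌ catalyst intermediate A (K = 590 L mol⁻¹, k = 16800 L mol⁻¹ h⁻¹)
    free catalyst + right-handed substrate ⇌ catalyst intermediate B (K = 21.0 L mol⁻¹, k = 19500 L mol⁻¹ h⁻¹)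
    partner + catalyst intermediate A → free catalyst + left-handed product (k = 3710 L mol⁻¹ h⁻¹)
    partner + catalyst intermediate B → free catalyst + right-handed product (k = 1360 L mol⁻¹ h⁻¹)
    gas ⇌ partner, rate k5*(csat - [partner]) (kL = 8.89 h⁻¹)
    free catalyst + impurity → spent catalyst (k = 54900 L mol⁻¹ h⁻¹)
    partner ⇌ dormant form (K = 0.970, k = 0.121 h⁻¹)

The winner is summer, with >99.9% against 86.2% for dusk, which held 3.44% left-handed and 46.6% right-handed substrate at 0.600 d, its spent catalyst at 29.8% of the catalyst charged, beside the 29.8% left out of the working share of 70.2%. The neighbour flask is dusk with 0.0075 mM impurity. Its share is 92.6%, so its working time of 0.555 d passes the working time of eta's third reading, and that reading gives an excess of 96.0%. That flask gave 96.8%, with 0.720% left-handed substrate left.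

The readings stem from a simulated flask from invented constants, and the scatter is random.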